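The cyclohexene ring (C1–C6) is cut at C1–C6 and C2=C3. Ring atoms C3–C6 are the four carbons of methyl vinyl ketone, and C2 is an aldehyde carbon whose α-carbon is C1, the ring methine that already carries the C7 methyl stereocentre. One amine-catalysed operation therefore joins (R)-5-silyloxy-3-methylpentanal to the enone by enamine Michael addition (C1–C6, fixing C1) and closes the ring by aldol condensation (C2=C3), giving a 4-substituted cyclohex-2-enone whose carbonyl becomes the C4 methyl carbinol. The precursor is a β-branched, α-unsubstituted aldehyde with C9 masked as a silyl ether; C9 is later joined to the C10–C15 iodoacrylate by chromium-mediated alkenylation.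

Key step: step 5

Numbering used below: ring C1 (CH carrying the chain), C2=C3, C4 (C(CH3)OH), C5, C6; chain C7 (CHCH3), C8, C9 (CHOAc), C10=C11 (CO2Me), C12–C15. Target configuration: 1S, 4R (hydroxyl trans to the side chain), 7R, 9S, C10=C11 E.

Remark (assumption on the chemistry): in step 1 the quinine-derived catalyst (DHQ)2AQN is taken to give the R half-ester 2. If the sign of rotation of 2 shows the opposite sense, the pseudoenantiomeric (DHQD)2AQN is used and nothing else changes.

Step 1
Reactants: 1 3-methylglutaric anhydride
Product: 2 (R)-5-methoxy-3-methyl-5-oxopentanoic acid (methyl hydrogen (R)-3-methylglutarate)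
Conditions: MeOH (10 equiv), (DHQ)2AQN (hydroquinine anthraquinone-1,4-diyl diether, cat.), Et2O, −40 °C
Reagents that add atoms: methanol, CO
Why: Alcoholytic desymmetrisation of a prochiral cyclic anhydride: the alkaloid acts as a chiral general base that directs methanol to one of the two enantiotopic carbonyl groups, which sets C7 (R) without any reaction at the stereocentre itself.

Step 2
Reactants: 2 (R)-5-methoxy-3-methyl-5-oxopentanoic acid
Product: 3 methyl (R)-5-hydroxy-3-methylpentanoate
Conditions: BH3·SMe2, THF, −10 °C to rt; MeOH quench
Reagents that add atoms: none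
Why: Chemoselective borane reduction of a carboxylic acid (through the acyloxyborane) in the presence of a methyl ester turns the acid terminus into the future C9 carbinol and leaves C7 untouched; the crude δ-hydroxy ester is carried on at once to avoid lactonisation.

Step 3
Reactants: 3 methyl (R)-5-hydroxy-3-methylpentanoate
Product: 4 methyl (R)-5-[(tert-butyldiphenylsilyl)oxy]-3-methylpentanoate
Conditions: TBDPSCl, imidazole, DMF, 0 °C to rt
Reagents that add atoms: tert-butyl(chloro)diphenylsilane, CC(C)(C)[Si](Cl)(c1ccccc1)c1ccccc1
Why: Imidazole-promoted silylation of the primary alcohol is fast and basic, so it outruns lactonisation, and the tert-butyldiphenylsilyl ether is chosen because it survives hydride, amine, hydroxide and organolithium reagents and is later removed by fluoride without acid or oxidant.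

Step 4
Reactants: 4 methyl (R)-5-[(tert-butyldiphenylsilyl)oxy]-3-methylpentanoate
Product: 5 (R)-5-[(tert-butyldiphenylsilyl)oxy]-3-methylpentanal
Conditions: iBu2AlH (1.1 equiv), CH2Cl2, −78 °C; aq. potassium sodium tartrate
Reagents that add atoms: none
Why: Low-temperature partial reduction of the ester by iBu2AlH stops at the tetrahedral aluminium hemiacetal, which gives the aldehyde on work-up; the carbon α to the new carbonyl is a methylene, so C7 cannot epimerise.

Step 5
Reactants: 5 (R)-5-[(tert-butyldiphenylsilyl)oxy]-3-methylpentanal; 6 but-3-en-2-one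
Product: 9 (S)-4-[(R)-4-[(tert-butyldiphenylsilyl)oxy]butan-2-yl]cyclohex-2-en-1-one, via 5-oxohexanal Michael adduct 7 (not isolated), via 3-hydroxycyclohexanone aldol adduct 8 (not isolated)
Conditions: (S)-α,α-diphenylprolinol trimethylsilyl ether (10 mol%), ethyl 3,4-dihydroxybenzoate (20 mol%), neat, 4 °C; then LiOH, iPrOH, rt
Reagents that add atoms: none
Why: The secondary amine condenses with 5 to the (E)-enamine, whose α-carbon C1 adds to the terminal carbon of 6 (C6) from the face not screened by the diphenyl(silyloxy)methyl group, and hydrolysis of the iminium releases keto-aldehyde 7; LiOH then generates the methyl-ketone enolate, which attacks the aldehyde carbon to give 8, and 8 loses water by E1cB to the conjugated enone. The closest known reaction type is the diarylprolinol ether-catalysed Michael addition of β-branched aldehydes to methyl vinyl ketone followed by base-mediated aldol condensation, the organocatalytic Robinson-type annulation used for 4-alkylcyclohex-2-enones of the bisabolane and cryptone series. The single ring (C1–C6) closes by a 6-(enolendo)-exo-trig aldol addition, because both enolate carbons (C3 and C4) lie inside the new ring and the aldehyde oxygen outside it. The new stereocentre C1 (S) is controlled by the catalyst: the S-configured pyrrolidine delivers the electrophile to the Si face of the enamine α-carbon, which corresponds to 1S here, and this control is expected to override the weak bias of the neighbouring C7 centre. The step needs mono-Michael addition at C1 and one regiochemistry of ring closure: the α-methylene of 5 forms the enamine readily whereas the α-branched adduct 7 does not, and of the enolisable positions of 7 only the ketone methyl (C3) can reach the aldehyde through a six-membered transition state. The short, mild hydroxide treatment is meant to keep C1 (α to the aldehyde in 7, γ to the carbonyl in 9) from epimerising.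

Step 6
Reactants: 9 (S)-4-[(R)-4-[(tert-butyldiphenylsilyl)oxy]butan-2-yl]cyclohex-2-en-1-one
Product: 10 (1R,4S)-4-[(R)-4-[(tert-butyldiphenylsilyl)oxy]butan-2-yl]-1-methylcyclohex-2-en-1-ol
Conditions: CeCl3 (anhydrous), MeLi, THF, −78 °C; aq. NH4Cl; chromatography to remove the C4 epimer
Reagents that add atoms: methyllithium, [Li]C
Why: Organocerium 1,2-addition to the enone carbonyl: the weakly basic, oxophilic methylcerium reagent suppresses enolisation (which would scramble C1) and conjugate addition, and attack along the axial trajectory of the half-chair that holds the C1 side chain pseudoequatorial places the methyl group cis and the hydroxyl trans to the side chain (4R), the C4 epimer being removed by chromatography.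

Step 7
Reactants: 10 (1R,4S)-4-[(R)-4-[(tert-butyldiphenylsilyl)oxy]butan-2-yl]-1-methylcyclohex-2-en-1-ol
Product: 11 (1R,4S)-4-[(R)-4-hydroxybutan-2-yl]-1-methylcyclohex-2-en-1-ol
Conditions: Bu4NF, THF, 0 °C to rt
Reagents that add atoms: none
Why: Fluoride-driven desilylation (formation of the strong Si–F bond) frees the primary C9 alcohol under basic conditions that leave the ionisable tertiary allylic alcohol alone.

Step 8
Reactants: 11 (1R,4S)-4-[(R)-4-hydroxybutan-2-yl]-1-methylcyclohex-2-en-1-ol
Product: 12 (R)-3-[(1S,4R)-4-hydroxy-4-methylcyclohex-2-en-1-yl]butanal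
Conditions: Dess–Martin periodinane, NaHCO3, CH2Cl2, 0 °C to rt; used directly in step 13
Reagents that add atoms: none
Why: Dess–Martin oxidation under hydrogencarbonate buffer converts the primary alcohol into the aldehyde; the tertiary alcohol has no carbinol hydrogen and C7 is β to the new carbonyl, so neither is affected.

Step 9
Reactants: 13 diethyl malonate (excess); 14 5-bromo-2-methylpent-2-ene
Product: 15 diethyl 2-(4-methylpent-3-en-1-yl)malonate
Conditions: NaOEt, EtOH, reflux
Reagents that add atoms: none
Why: Malonic ester alkylation, an SN2 reaction of the stabilised enolate at a primary homoallylic bromide, with the malonate in excess to suppress dialkylation.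

Step 10
Reactants: 15 diethyl 2-(4-methylpent-3-en-1-yl)malonate
Product: 16 diethyl 2-(diiodomethyl)-2-(4-methylpent-3-en-1-yl)malonate
Conditions: NaH, CHI3, Et2O, reflux
Reagents that add atoms: iodoform, [I][CH]([I])[I]
Why: Diiodomethylation of the malonate enolate with iodoform, the first stage of the established route from alkylmalonates to (E)-3-iodo-2-alkylacrylic acids; the fully substituted carbon formed cannot react again.

Step 11
Reactants: 16 diethyl 2-(diiodomethyl)-2-(4-methylpent-3-en-1-yl)malonate
Product: 18 (E)-2-(iodomethylidene)-6-methylhept-5-enoic acid, via diiodomethyl malonic diacid 17 (not isolated)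
Conditions: KOH, EtOH–H2O, reflux; then aq. HCl, 0 °C
Reagents that add atoms: potassium hydroxide, [K+].[OH-]
Why: Saponification gives the malonate dianion of 17, which loses CO2 and iodide in a Grob-type decarboxylative elimination; as in the known 2-methyl series the iodine ends trans to the carboxyl group (E).

Step 12
Reactants: 18 (E)-2-(iodomethylidene)-6-methylhept-5-enoic acid
Product: 19 methyl (E)-2-(iodomethylidene)-6-methylhept-5-enoate
Conditions: MeI, K2CO3, DMF, rt
Reagents that add atoms: iodomethane, CI
Why: SN2 O-methylation of the carboxylate under mild carbonate base leaves the vinyl iodide and both alkene geometries unchanged.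

Step 13
Reactants: 12 (R)-3-[(1S,4R)-4-hydroxy-4-methylcyclohex-2-en-1-yl]butanal; 19 methyl (E)-2-(iodomethylidene)-6-methylhept-5-enoate
Product: 20 methyl (2E,4S,6R)-4-hydroxy-6-[(1S,4R)-4-hydroxy-4-methylcyclohex-2-en-1-yl]-2-(4-methylpent-3-en-1-yl)hept-2-enoate
Conditions: CrCl2 (cat.), chiral 4-substituted oxazoline N-aryl methanesulfonamide ligand (cat., antipode giving 9S), 1,8-bis(dimethylamino)naphthalene, NiCl2(2,9-dimethyl-1,10-phenanthroline) (cat.), Mn powder, Cp2ZrCl2, LiCl, MeCN, rt
Reagents that add atoms: none
Why: Nozaki–Hiyama–Kishi alkenylation: zerovalent nickel inserts into the C–I bond, transmetalation gives an alkenyl species of trivalent chromium that adds to the aldehyde with retention of the E geometry, and the chiral sulfonamide ligand on chromium selects the aldehyde face and sets C9 (S) under reagent control (ligand antipode assigned in a small-scale trial, C9 checked by MTPA ester analysis), while the tertiary alcohol and the ester are tolerated and the carbinol lying trans to the ester cannot lactonise.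

Step 14
Reactants: 20 methyl (2E,4S,6R)-4-hydroxy-6-[(1S,4R)-4-hydroxy-4-methylcyclohex-2-en-1-yl]-2-(4-methylpent-3-en-1-yl)hept-2-enoate
Product: 21 methyl (2E,4S,6R)-4-acetoxy-6-[(1S,4R)-4-hydroxy-4-methylcyclohex-2-en-1-yl]-2-(4-methylpent-3-en-1-yl)hept-2-enoate (CNP0360342.1)
Conditions: Ac2O (1.2 equiv), pyridine, DMAP (cat.), CH2Cl2, 0 °C
Reagents that add atoms: acetic anhydride, CC(=O)OC(C)=O
Why: Nucleophile-catalysed acylation is much faster at the secondary allylic alcohol than at the hindered tertiary one, so a slight excess of Ac2O at 0 °C acetylates only the C9 hydroxyl, with retention at C9.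

Compound list
1 | 3-methylglutaric anhydride (4-methyloxane-2,6-dione) | CC1CC(=O)OC(=O)C1 | starting material
2 | (R)-5-methoxy-3-methyl-5-oxopentanoic acid | OC(=O)C[C@@H](C)CC(=O)OC | intermediate
3 | methyl (R)-5-hydroxy-3-methylpentanoate | OCC[C@@H](C)CC(=O)OC | intermediate
4 | methyl (R)-5-[(tert-butyldiphenylsilyl)oxy]-3-methylpentanoate | CC(C)(C)[Si](OCC[C@@H](C)CC(=O)OC)(c1ccccc1)c1ccccc1 | intermediate
5 | (R)-5-[(tert-butyldiphenylsilyl)oxy]-3-methylpentanal | CC(C)(C)[Si](OCC[C@@H](C)CC=O)(c1ccccc1)c1ccccc1 | intermediate
6 | but-3-en-2-one | CC(=O)C=C | starting material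
7 | (S)-2-[(R)-4-[(tert-butyldiphenylsilyl)oxy]butan-2-yl]-5-oxohexanal | CC(C)(C)[Si](OCC[C@@H](C)[C@H](CCC(C)=O)C=O)(c1ccccc1)c1ccccc1 | intermediate
8 | (4S)-4-[(R)-4-[(tert-butyldiphenylsilyl)oxy]butan-2-yl]-3-hydroxycyclohexan-1-one (either carbinol epimer) | CC(C)(C)[Si](OCC[C@@H](C)[C@H]1C(O)CC(=O)CC1)(c1ccccc1)c1ccccc1 | intermediate
9 | (S)-4-[(R)-4-[(tert-butyldiphenylsilyl)oxy]butan-2-yl]cyclohex-2-en-1-one | CC(C)(C)[Si](OCC[C@@H](C)[C@H]1C=CC(=O)CC1)(c1ccccc1)c1ccccc1 | intermediate
10 | (1R,4S)-4-[(R)-4-[(tert-butyldiphenylsilyl)oxy]butan-2-yl]-1-methylcyclohex-2-en-1-ol | CC(C)(C)[Si](OCC[C@@H](C)[C@H]1C=C[C@](C)(O)CC1)(c1ccccc1)c1ccccc1 | intermediate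
11 | (1R,4S)-4-[(R)-4-hydroxybutan-2-yl]-1-methylcyclohex-2-en-1-ol | OCC[C@@H](C)[C@H]1C=C[C@](C)(O)CC1 | intermediate
12 | (R)-3-[(1S,4R)-4-hydroxy-4-methylcyclohex-2-en-1-yl]butanal | O=CC[C@@H](C)[C@H]1C=C[C@](C)(O)CC1 | intermediate
13 | diethyl malonate | CCOC(=O)CC(=O)OCC | starting material
14 | 5-bromo-2-methylpent-2-ene | CC(C)=CCCBr | starting material
15 | diethyl 2-(4-methylpent-3-en-1-yl)malonate | CCOC(=O)C(CCC=C(C)C)C(=O)OCC | intermediate
16 | diethyl 2-(diiodomethyl)-2-(4-methylpent-3-en-1-yl)malonate | CCOC(=O)C(CCC=C(C)C)(C([I])[I])C(=O)OCC | intermediate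
17 | 2-(diiodomethyl)-2-(4-methylpent-3-en-1-yl)malonic acid (present as its dipotassium salt) | OC(=O)C(CCC=C(C)C)(C([I])[I])C(=O)O | intermediate
18 | (E)-2-(iodomethylidene)-6-methylhept-5-enoic acid (iodine trans to the carboxyl group) | OC(=O)/C(=C/I)CCC=C(C)C | intermediate
19 | methyl (E)-2-(iodomethylidene)-6-methylhept-5-enoate | COC(=O)/C(=C/I)CCC=C(C)C | intermediate
20 | methyl (2E,4S,6R)-4-hydroxy-6-[(1S,4R)-4-hydroxy-4-methylcyclohex-2-en-1-yl]-2-(4-methylpent-3-en-1-yl)hept-2-enoate | COC(=O)/C(=C/[C@H](C[C@@H](C)[C@H]1C=C[C@](C)(O)CC1)O)CCC=C(C)C | intermediate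
21 | methyl (2E,4S,6R)-4-acetoxy-6-[(1S,4R)-4-hydroxy-4-methylcyclohex-2-en-1-yl]-2-(4-methylpent-3-en-1-yl)hept-2-enoate | COC(=O)/C(=C/[C@H](C[C@@H](C)[C@H]1C=C[C@](C)(O)CC1)OC(C)=O)CCC=C(C)C | target

Total step count: 14 (main line steps 1–8, 13 and 14; iodoacrylate branch steps 9–12).
Longest linear sequence: 10 steps (1–8, 13, 14) from 3-methylglutaric anhydride.

Steps most likely to fail

Step 5. The catalyst may not fully override the adjacent C7 centre in the Michael addition, C1 may erode by enolisation during the base-mediated ring closure, or self-aldol of the aldehyde may compete. The fallback sets C1 by auxiliary control instead of catalyst control. It sets out from 5, which is condensed with (R)-1-amino-2-(methoxymethyl)pyrrolidine to the RAMP hydrazone F1. Deprotonation with LiN(iPr)2 in THF and alkylation of the azaenolate at low temperature with 2-(2-iodoethyl)-2-methyl-1,3-dioxolane (SAMP/RAMP hydrazone alkylation; the auxiliary antipode is the one the azaenolate model assigns to 1S) should give the alkylated hydrazone F2. Ozonolysis in CH2Cl2 at −78 °C releases the ketal aldehyde F3. Pyridinium p-toluenesulfonate in wet acetone then unmasks the ketone, and the route is rejoined at keto-aldehyde 7, which is closed to 9 with LiOH in iPrOH as in the second stage of step 5.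

Step 6. The remote C1 substituent may give only weak facial discrimination in the methyl addition, so that much of the C4 epimer forms and the separation becomes wasteful. The fallback replaces substrate control by catalyst control and a polar addition by a carbometalation. It sets out from 9, which is treated with AlMe3 in THF in the presence of [RhCl(cod)]2 and the BINAP antipode that directs methyl to the face syn to the side chain. A chiral methyl complex of monovalent rhodium adds 1,2 to cyclic enones, a reaction type known for cyclohex-2-enone and 4-substituted analogues. The fallback returns directly at 10 and makes no new compound (F0).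

Step 13. The ligand may not control the aldehyde face well enough (the β-stereocentre C7 offers no useful induction), or turnover may be slow because the free tertiary alcohol binds the oxophilic metals. The fallback sets C9 by ketone reduction instead of during C–C bond formation. It sets out from 12 and 19, which are coupled without a chiral ligand (CrCl2 in excess, NiCl2 cat., DMSO, rt) to give 20 together with its 9R epimer F4. Dess–Martin oxidation of the mixture (only the secondary allylic alcohol can react) gives the 4-oxo enoate F5. Corey–Bakshi–Shibata reduction with (R)-2-methyl-CBS-oxazaborolidine and BH3·SMe2 in THF at low temperature, with the alkenyl group acting as the larger ketone substituent, should return the 9S alcohol, so the route is rejoined at 20.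

Further compounds
F1 | step 5 | RAMP hydrazone of 5, (E)-N-[(R)-2-(methoxymethyl)pyrrolidin-1-yl]imine of (R)-5-[(tert-butyldiphenylsilyl)oxy]-3-methylpentanal | CC(C)(C)[Si](OCC[C@@H](C)C/C=N/N1CCC[C@@H]1COC)(c1ccccc1)c1ccccc1
F2 | step 5 | RAMP hydrazone of (S)-2-[(R)-4-[(tert-butyldiphenylsilyl)oxy]butan-2-yl]-4-(2-methyl-1,3-dioxolan-2-yl)butanal | CC(C)(C)[Si](OCC[C@@H](C)[C@H](CCC1(C)OCCO1)/C=N/N1CCC[C@@H]1COC)(c1ccccc1)c1ccccc1
F3 | step 5 | (S)-2-[(R)-4-[(tert-butyldiphenylsilyl)oxy]butan-2-yl]-4-(2-methyl-1,3-dioxolan-2-yl)butanal | CC(C)(C)[Si](OCC[C@@H](C)[C@H](CCC1(C)OCCO1)C=O)(c1ccccc1)c1ccccc1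
F0 | step 6 | none | none
F4 | step 13 | methyl (2E,4R,6R)-4-hydroxy-6-[(1S,4R)-4-hydroxy-4-methylcyclohex-2-en-1-yl]-2-(4-methylpent-3-en-1-yl)hept-2-enoate | COC(=O)/C(=C/[C@@H](C[C@@H](C)[C@H]1C=C[C@](C)(O)CC1)O)CCC=C(C)C
F5 | step 13 | methyl (2E,6R)-6-[(1S,4R)-4-hydroxy-4-methylcyclohex-2-en-1-yl]-2-(4-methylpent-3-en-1-yl)-4-oxohept-2-enoate | COC(=O)/C(=C/C(=O)C[C@@H](C)[C@H]1C=C[C@](C)(O)CC1)CCC=C(C)C
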